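Start from the first product: in the flask, followed for 40.0 min, it stands flat near 25%, while the substrate has lost more, about 62.0%. So part of what reacted has gone elsewhere, and that part may have cost a second reagent.

| setting | red | flask |
|---|---|---|
| substrate | 1 M | 1.0 M |
| reagent | 0.90 equiv | 0.900 equiv |
| scavenger | 0.80 equiv | 0.800 equiv |
| remark | the very flask that is asked about, followed so far |  |
| time |  | 5.0 h |

red run (percent of the substrate charged)

| time / min | substrate / % | first product / % |
|---|---|---|
| 2.00 | 89 | 10 |
| 6.00 | 69 | 11 |
| 10.0 | 61 | 15 |
| 15.0 | 49 | 22 |
| 20.0 | 48 | 26 |
| 30.0 | 37 | 26 |
| 40.0 | 39 | 25 |

(each reading ± 2 percentage points)

* part of the substrate that has reacted at 5.0 h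
* share of the unused reagent that is free and not bound as idle adduct, at 5.0 h

- the earlier runs were read with a standard deviation of 2 percentage points
- the earlier runs do not show how much of reagent is bound; that part of a forecast is a guess

Bound c from below by the 62.0% already read. Bound it from above by the reagent, taken as the limiting reagent: at one reagent per substrate, the charge of 0.900 equiv is the ceiling.

Now tighten the top. The apparent rate constant of substrate loss is 0.0618 /min up to 6.00 min and 0.0104 /min from 20.0 min to 40.0 min. Take it as proportional to free reagent, with the early value standing for the full charge, and about 0.151 is estimated to remain free in that later stretch. That gives the reagent bill, 1.21, the reagent spent or bound per substrate reacted, a value read from scattered readings. If the bill does not fall, the charge pays for 74.5%. My bracket therefore ends there, with the scatter of the readings in it, and I commit to its top.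

The forecast puts c at 70%, inside the bracket, and the free share at 40%: “The free share is essentially a guess”.

The flask gives 74.9% reacted and 43.7% free, c lying 0.40 percentage points above the top of the bracket. In this flask at 5.00 h the free reagent left is 0.024% of its charge, less than the 25% of substrate left. At the bill as read, 74.9% of substrate costs 0.906, against 0.900 equiv charged.

    substrate + reagent → first product + released group (k = 0.0450 /M/min)
    substrate + reagent → other mono adduct + released group (k = 0.0550 /M/min)
    reagent + first product → double product + released group (k = 0.0160 /M/min)
    reagent + other mono adduct → double product + released group (k = 0.0370 /M/min)
    reagent + released group ⇌ idle adduct, settled at all times (K = 13.0 /M)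
    scavenger + released group → scavenged by-product (k = 3.00 /M/min)

On the neighbour charged with 0.360 equiv of reagent, the bill gives 29.8% reacted. The simulation gives 34.0%, more, with reagent at 0% and double product at 1.99%.

Readings and results stem from a simulated flask for substances that don't exist; noise was put on by code.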